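**Retrosynthetic overview**
- The last bond made is C4(flavan)–C2'(flavonol ring B): acid-mediated, biomimetic capture of the fisetinidol C4 cation, generated from the (2R,3S,4R)-flavan-3,4-diol, by commercial robinetin, with attack trans to the 3-OH setting C4.
- The diol comes from (2R,3R)-fustin. Its ring C is closed in one operation by inserting a ring-A aryne between the C2 alkoxide and the C4 Weinreb amide of an acyclic anti-aldol fragment, forming O1–C8a and C4a–C4 together.
- Enabling feature: O1 and C4 of ring C sit on the adjacent carbons C8a and C4a of ring A (an ortho edge, hence an aryne). C4 is a doubly benzylic carbon that can be carried at the ketone level and ionised later. C5 is unsubstituted, so a temporary C5 chlorine can steer the aryne regiochemistry and is removed with the benzyl groups.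
- Ring order: rings A and B of the flavan arrive as arenes, ring C is formed in the key step, and the three flavonol rings arrive intact in robinetin. C2 and C3 are set beforehand by an anti-selective glycolate aldol.

Key step: step 7

Assumption: the open-transition-state anti glycolate aldol of the (4S)-benzyl oxazolidinethione is taken to proceed through the thiocarbonyl-chelated Z-enolate on the face opposite the benzyl group, giving the (2R,3R) adduct; if the sense proves opposite, the (4R) auxiliary would be used.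

Step 1
Reactants: 1 4-(benzyloxy)phenol
Product: 2 4-(benzyloxy)-2-chlorophenol
Conditions: SO2Cl2 (1.0 equiv), i-Bu2NH (cat.), toluene, 0 °C to rt
Reagents that add atoms: sulfuryl chloride, O=S(=O)(Cl)Cl
Why: Electrophilic aromatic chlorination of a para-blocked phenol should occur ortho to the free hydroxyl, the stronger director, with the amine catalyst delivering chlorine next to the OH.

Step 2
Reactants: 2 4-(benzyloxy)-2-chlorophenol
Product: 3 4-(benzyloxy)-2-bromo-6-chlorophenol
Conditions: NBS (1.0 equiv), i-Pr2NH (cat.), CH2Cl2, 0 °C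
Reagents that add atoms: N-bromosuccinimide, O=C1CCC(=O)N1Br
Why: Electrophilic aromatic bromination should take the only remaining position ortho to the phenol hydroxyl.

Step 3
Reactants: 3 4-(benzyloxy)-2-bromo-6-chlorophenol
Product: 6 4-(benzyloxy)-2-chloro-6-(trimethylsilyl)phenyl trifluoromethanesulfonate, via aryl trimethylsilyl ether 4 (not isolated), via lithium 2-silylphenolate 5 (not isolated)
Conditions: (Me3Si)2NH, THF, 65 °C, then evaporation; n-BuLi, THF, −100 to −78 °C; Tf2O, −78 °C to rt
Reagents that add atoms: hexamethyldisilazane, C[Si](C)(C)N[Si](C)(C)C; trifluoromethanesulfonic anhydride, O=S(=O)(OS(=O)(=O)C(F)(F)F)C(F)(F)F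
Why: O-silylation, selective bromine–lithium exchange (the chloride is inert at this temperature), retro-Brook 1,3-migration of silicon from oxygen to carbon and O-triflation of the phenolate form the standard sequence to 2-(trimethylsilyl)aryl triflates.

Step 4
Reactants: 7 (4S)-4-benzyl-1,3-oxazolidine-2-thione; 8 (benzyloxy)acetyl chloride
Product: 9 (4S)-4-benzyl-3-[(benzyloxy)acetyl]-1,3-oxazolidine-2-thione
Conditions: Et3N, CH2Cl2, 0 °C
Reagents that add atoms: none
Why: N-acylation of the acidic thiocarbamate N–H by the acid chloride should give the N-glycolyl auxiliary without touching the stereocentre.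

Step 5
Reactants: 9 (4S)-4-benzyl-3-[(benzyloxy)acetyl]-1,3-oxazolidine-2-thione; 10 3,4-bis(benzyloxy)benzaldehyde
Product: 12 (4S)-4-benzyl-3-[(2R,3R)-2-(benzyloxy)-3-[3,4-bis(benzyloxy)phenyl]-3-hydroxypropanoyl]-1,3-oxazolidine-2-thione, via trichlorotitanium Z-enolate 11 (not isolated)
Conditions: TiCl4 (1.05 equiv), i-Pr2NEt (1.1 equiv), CH2Cl2, −78 °C; then 10 premixed with TiCl4 (2 equiv), −78 °C; aq. NH4Cl
Reagents that add atoms: none
Why: In this titanium-enolate anti-selective glycolate aldol of an N-glycolyloxazolidinethione, the thiocarbonyl-chelated Z-enolate 11 should be attacked on the face opposite the benzyl group by the TiCl4-activated aldehyde through an open antiperiplanar transition state, which sets C2 (R) by auxiliary control and C3 (R) in the anti relationship.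

Step 6
Reactants: 12 (4S)-4-benzyl-3-[(2R,3R)-2-(benzyloxy)-3-[3,4-bis(benzyloxy)phenyl]-3-hydroxypropanoyl]-1,3-oxazolidine-2-thione
Product: 13 (2R,3R)-2-(benzyloxy)-3-[3,4-bis(benzyloxy)phenyl]-3-hydroxy-N-methoxy-N-methylpropanamide
Conditions: MeNH(OMe)·HCl, imidazole, CH2Cl2, rt
Reagents that add atoms: N,O-dimethylhydroxylamine hydrochloride, CNOC.Cl
Why: Aminolysis of the activated N-acyl oxazolidinethione should give the Weinreb amide under conditions too mild for retro-aldol cleavage or epimerisation, and it returns the auxiliary.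

Step 7
Reactants: 13 (2R,3R)-2-(benzyloxy)-3-[3,4-bis(benzyloxy)phenyl]-3-hydroxy-N-methoxy-N-methylpropanamide; 6 4-(benzyloxy)-2-chloro-6-(trimethylsilyl)phenyl trifluoromethanesulfonate
Product: 17 (2R,3R)-3,7-bis(benzyloxy)-2-[3,4-bis(benzyloxy)phenyl]-5-chloro-2,3-dihydro-4H-chromen-4-one, via sodium alkoxide 14 (not isolated), via 5-(benzyloxy)-3-chlorobenzyne 15 (not isolated), via chroman-4-olate hemiaminal 16 (not isolated)
Conditions: NaH (1.05 equiv), THF, 0 °C; then 6 (1.5 equiv), CsF (3 equiv), 18-crown-6, THF, 0 °C to rt; aq. NH4Cl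
Reagents that add atoms: none
Why: Proposed new method: the alkoxide 14 should add to the fluoride-generated aryne 15 at the carbon remote from chlorine (the future C8a), and the ortho-chloroaryl anion formed at the future C4a should attack the tethered N-methoxy-N-methylamide to give the tetrahedral adduct 16, which releases the C4 ketone only on work-up; the closest known reaction type is the fluoride-triggered tandem O-arylation and intramolecular acylation of arynes with salicylate esters that gives xanthones, extended here to a secondary aliphatic alkoxide and a Weinreb amide. Ring C is closed as a formal [4+2] annulation that joins the four-atom unit O1–C2–C3–C4 to the two aryne carbons, the second bond by 6-exo-trig attack on the amide carbonyl. No stereocentre of 17 is created: C2 and C3 are carried over from 13 with retention because neither C–O bond is broken, and the persistent adduct 16 keeps C3–H from lying alpha to a ketone while base is present. The step needs regioselective alkoxide addition, which the C5 chlorine should secure by distorting the aryne so that nucleophiles attack the distal carbon and the charge develops next to chlorine, the remote 7-benzyloxy group exerting only a weak opposing bias. It also needs C-acylation to outrun protonation of the aryl anion or its loss of chloride, which the proton-free preformed alkoxide, the six-membered transition state and the poor leaving-group ability of chloride should secure.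

Step 8
Reactants: 17 (2R,3R)-3,7-bis(benzyloxy)-2-[3,4-bis(benzyloxy)phenyl]-5-chloro-2,3-dihydro-4H-chromen-4-one
Product: 18 (2R,3R)-2-(3,4-dihydroxyphenyl)-3,7-dihydroxy-2,3-dihydro-4H-chromen-4-one [(2R,3R)-fustin]
Conditions: H2 (1 atm), Pd(OH)2/C, NaOAc, EtOAc–MeOH, rt
Reagents that add atoms: none
Why: Palladium-catalysed hydrogenolysis should cleave the four O-benzyl ethers and, buffered by acetate, the temporary aryl C–Cl bond in one operation, while the chromanone carbonyl (a vinylogous ester through O1 and the 7-oxygen) and both stereocentres survive.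

Step 9
Reactants: 18 (2R,3R)-fustin
Product: 19 (2R,3S,4R)-2-(3,4-dihydroxyphenyl)-3,4-dihydro-2H-chromene-3,4,7-triol [2,3-trans-3,4-trans-leucofisetinidin, mollisacacidin]
Conditions: NaBH4, EtOH, 0 °C to rt; pH 6 phosphate buffer work-up
Reagents that add atoms: none
Why: Borohydride reduction of a dihydroflavonol should deliver hydride to C4 and give the 2,3-trans-3,4-trans diol, whose C4 configuration is erased again when C4 is ionised in step 10.

Step 10
Reactants: 19 mollisacacidin; 20 robinetin (3,7-dihydroxy-2-(3,4,5-trihydroxyphenyl)-4H-chromen-4-one)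
Product: 22 2-{2-[(2R,3S,4S)-2-(3,4-dihydroxyphenyl)-3,7-dihydroxy-3,4-dihydro-2H-chromen-4-yl]-3,4,5-trihydroxyphenyl}-3,7-dihydroxy-4H-chromen-4-one (target), via fisetinidol C4 cation 21 (not isolated)
Conditions: 0.1 M aq. HCl–1,4-dioxane (1:1), 20 (4 equiv), rt, Ar
Reagents that add atoms: none
Why: In this biomimetic acid-catalysed flavan-3,4-diol condensation (Friedel–Crafts alkylation), loss of water gives the C4 benzylic cation 21, stabilised by the para 7-hydroxyl, which should be captured by C2' (equivalent to C6') of robinetin ring B, ortho to 3'-OH and para to 5'-OH, from the face anti to the C3 hydroxyl, setting C4 (S) in the 2,3-trans-3,4-trans array.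

**Compound list**
1 | 4-(benzyloxy)phenol | Oc1ccc(OCc2ccccc2)cc1 | starting material
2 | 4-(benzyloxy)-2-chlorophenol | Oc1ccc(OCc2ccccc2)cc1Cl | intermediate
3 | 4-(benzyloxy)-2-bromo-6-chlorophenol | Oc1c(Br)cc(OCc2ccccc2)cc1Cl | intermediate
4 | [4-(benzyloxy)-2-bromo-6-chlorophenoxy]trimethylsilane | C[Si](C)(C)Oc1c(Br)cc(OCc2ccccc2)cc1Cl | intermediate
5 | lithium 4-(benzyloxy)-2-chloro-6-(trimethylsilyl)phenolate | [Li+].[O-]c1c(Cl)cc(OCc2ccccc2)cc1[Si](C)(C)C | intermediate
6 | 4-(benzyloxy)-2-chloro-6-(trimethylsilyl)phenyl trifluoromethanesulfonate | C[Si](C)(C)c1cc(OCc2ccccc2)cc(Cl)c1OS(=O)(=O)C(F)(F)F | intermediate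
7 | (4S)-4-benzyl-1,3-oxazolidine-2-thione | S=C1N[C@@H](Cc2ccccc2)CO1 | starting material
8 | (benzyloxy)acetyl chloride | O=C(Cl)COCc1ccccc1 | starting material
9 | (4S)-4-benzyl-3-[(benzyloxy)acetyl]-1,3-oxazolidine-2-thione | O=C(COCc1ccccc1)N1C(=S)OC[C@@H]1Cc1ccccc1 | intermediate
10 | 3,4-bis(benzyloxy)benzaldehyde | O=Cc1ccc(OCc2ccccc2)c(OCc2ccccc2)c1 | starting material
11 | trichlorotitanium (Z)-enolate of 9 | Cl[Ti](Cl)(Cl)O/C(=C\OCc1ccccc1)N1C(=S)OC[C@@H]1Cc1ccccc1 | intermediate
12 | (4S)-4-benzyl-3-[(2R,3R)-2-(benzyloxy)-3-[3,4-bis(benzyloxy)phenyl]-3-hydroxypropanoyl]-1,3-oxazolidine-2-thione | O=C([C@H](OCc1ccccc1)[C@H](O)c1ccc(OCc2ccccc2)c(OCc2ccccc2)c1)N1C(=S)OC[C@@H]1Cc1ccccc1 | intermediate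
13 | (2R,3R)-2-(benzyloxy)-3-[3,4-bis(benzyloxy)phenyl]-3-hydroxy-N-methoxy-N-methylpropanamide | CON(C)C(=O)[C@H](OCc1ccccc1)[C@H](O)c1ccc(OCc2ccccc2)c(OCc2ccccc2)c1 | intermediate
14 | sodium (1R,2R)-2-(benzyloxy)-1-[3,4-bis(benzyloxy)phenyl]-3-[methoxy(methyl)amino]-3-oxopropan-1-olate | [Na+].CON(C)C(=O)[C@H](OCc1ccccc1)[C@H]([O-])c1ccc(OCc2ccccc2)c(OCc2ccccc2)c1 | intermediate
15 | 5-(benzyloxy)-3-chlorobenzyne (5-(benzyloxy)-3-chloro-1,2-didehydrobenzene) | ClC1=CC(OCc2ccccc2)=CC#C1 | intermediate
16 | sodium (2R,3R)-3,7-bis(benzyloxy)-2-[3,4-bis(benzyloxy)phenyl]-5-chloro-4-[methoxy(methyl)amino]-3,4-dihydro-2H-chromen-4-olate (C4 undefined) | [Na+].CON(C)C1([O-])[C@H](OCc2ccccc2)[C@@H](c2ccc(OCc3ccccc3)c(OCc3ccccc3)c2)Oc2cc(OCc3ccccc3)cc(Cl)c21 | intermediate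
17 | (2R,3R)-3,7-bis(benzyloxy)-2-[3,4-bis(benzyloxy)phenyl]-5-chloro-2,3-dihydro-4H-chromen-4-one (2,3-trans) | O=C1[C@H](OCc2ccccc2)[C@@H](c2ccc(OCc3ccccc3)c(OCc3ccccc3)c2)Oc2cc(OCc3ccccc3)cc(Cl)c12 | intermediate
18 | (2R,3R)-2-(3,4-dihydroxyphenyl)-3,7-dihydroxy-2,3-dihydro-4H-chromen-4-one, (2R,3R)-fustin | O=C1[C@H](O)[C@@H](c2ccc(O)c(O)c2)Oc2cc(O)ccc12 | intermediate
19 | (2R,3S,4R)-2-(3,4-dihydroxyphenyl)-3,4-dihydro-2H-chromene-3,4,7-triol, mollisacacidin | O[C@@H]1c2ccc(O)cc2O[C@H](c2ccc(O)c(O)c2)[C@H]1O | intermediate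
20 | robinetin, 3,7-dihydroxy-2-(3,4,5-trihydroxyphenyl)-4H-chromen-4-one | O=c1c(O)c(-c2cc(O)c(O)c(O)c2)oc2cc(O)ccc12 | starting material
21 | (2R,3S)-2-(3,4-dihydroxyphenyl)-3,7-dihydroxy-3,4-dihydro-2H-chromen-4-ylium (fisetinidol C4 cation) | [CH+]1c2ccc(O)cc2O[C@H](c2ccc(O)c(O)c2)[C@H]1O | intermediate
22 | 2-{2-[(2R,3S,4S)-2-(3,4-dihydroxyphenyl)-3,7-dihydroxy-3,4-dihydro-2H-chromen-4-yl]-3,4,5-trihydroxyphenyl}-3,7-dihydroxy-4H-chromen-4-one | O=c1c(O)c(-c2cc(O)c(O)c(O)c2[C@@H]2c3ccc(O)cc3O[C@H](c3ccc(O)c(O)c3)[C@H]2O)oc2cc(O)ccc12 | target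

**Totals**
Total step count: 10. Longest linear sequence: 7 steps (steps 4 to 10; the branch through steps 1 to 3 and then 7 to 10 is equally long).

**Steps most likely to fail**

Step 7 (proposed new method). The aryl anion may be protonated, or may lose chloride to form a second aryne, before it is acylated. The alkoxide may fragment by retro-aldol reaction, and part of it may add at the wrong aryne carbon. The fallback sets out from 13 and comes back at 18, and makes the two bonds in two known operations. Ullmann-type etherification of 13 with 4-(benzyloxy)-1-bromo-2-iodobenzene F1 (made from commercial 4-bromo-3-iodophenol with BnBr and K2CO3 in DMF) under CuI, 3,4,7,8-tetramethyl-1,10-phenanthroline and Cs2CO3 in toluene at 80 °C should engage only the C–I bond and give the aryl ether (2R,3R)-2-(benzyloxy)-3-[5-(benzyloxy)-2-bromophenoxy]-3-[3,4-bis(benzyloxy)phenyl]-N-methoxy-N-methylpropanamide F2. Bromine–lithium exchange with t-BuLi in THF at −78 °C and Parham cyclization of the aryllithium onto the Weinreb amide should then give the chlorine-free chromanone (2R,3R)-3,7-bis(benzyloxy)-2-[3,4-bis(benzyloxy)phenyl]-2,3-dihydro-4H-chromen-4-one F3. Hydrogenolysis (H2, Pd(OH)2/C, EtOAc–MeOH) should deliver 18.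

Step 10. The C4 cation may be captured by ring A of a second diol molecule or of the product (oligomerisation), robinetin may be alkylated twice, and attack may occur in part on the face cis to the C3 hydroxyl. The fallback sets out from 19 and comes back at 22, and separates ionisation from coupling. Acid-catalysed thiolysis of 19 with phenylmethanethiol (AcOH, EtOH, rt) should trap the cation as the stable, purifiable thioether (2R,3R,4R)-4-(benzylsulfanyl)-2-(3,4-dihydroxyphenyl)-3,4-dihydro-2H-chromene-3,7-diol F4 (either C4 epimer serves). Thiophilic activation with AgBF4 in THF at 0 °C in the presence of excess 20 should then release the cation under non-acidic conditions and give 22.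

Step 5. The open transition state may give poor anti/syn selectivity or the opposite facial sense, and the electron-rich benzylic titanium alkoxide may ionise under the excess Lewis acid. The fallback sets out from 10 and comes back at 17, and relies on a closed transition state whose sense is secure plus thermodynamic control at C3. Evans syn-aldol reaction (Bu2BOTf, Et3N, CH2Cl2, −78 to 0 °C) of commercial (4S)-4-benzyl-3-[(benzyloxy)acetyl]-1,3-oxazolidin-2-one with 10 should give the syn adduct (4S)-4-benzyl-3-[(2S,3R)-2-(benzyloxy)-3-[3,4-bis(benzyloxy)phenyl]-3-hydroxypropanoyl]-1,3-oxazolidin-2-one F5, in which the benzylic carbinol already has the required (R) configuration. Transamination (MeNH(OMe)·HCl, AlMe3, CH2Cl2, 0 °C) should give the syn Weinreb amide (2S,3R)-2-(benzyloxy)-3-[3,4-bis(benzyloxy)phenyl]-3-hydroxy-N-methoxy-N-methylpropanamide F6. Annulation with 6 under the conditions of step 7 should give the 2,3-cis chromanone (2R,3S)-3,7-bis(benzyloxy)-2-[3,4-bis(benzyloxy)phenyl]-5-chloro-2,3-dihydro-4H-chromen-4-one F7. DBU in toluene at rt should epimerise C3, now alpha to the C4 carbonyl, to the more stable 2,3-trans isomer 17.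

**Further compounds**
F1 | step 7 | 4-(benzyloxy)-1-bromo-2-iodobenzene | Brc1ccc(OCc2ccccc2)cc1I
F2 | step 7 | (2R,3R)-2-(benzyloxy)-3-[5-(benzyloxy)-2-bromophenoxy]-3-[3,4-bis(benzyloxy)phenyl]-N-methoxy-N-methylpropanamide | CON(C)C(=O)[C@H](OCc1ccccc1)[C@H](Oc1cc(OCc2ccccc2)ccc1Br)c1ccc(OCc2ccccc2)c(OCc2ccccc2)c1
F3 | step 7 | (2R,3R)-3,7-bis(benzyloxy)-2-[3,4-bis(benzyloxy)phenyl]-2,3-dihydro-4H-chromen-4-one | O=C1[C@H](OCc2ccccc2)[C@@H](c2ccc(OCc3ccccc3)c(OCc3ccccc3)c2)Oc2cc(OCc3ccccc3)ccc12
F4 | step 10 | (2R,3R,4R)-4-(benzylsulfanyl)-2-(3,4-dihydroxyphenyl)-3,4-dihydro-2H-chromene-3,7-diol | C(S[C@@H]1c2ccc(O)cc2O[C@H](c2ccc(O)c(O)c2)[C@H]1O)c1ccccc1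
F5 | step 5 | (4S)-4-benzyl-3-[(2S,3R)-2-(benzyloxy)-3-[3,4-bis(benzyloxy)phenyl]-3-hydroxypropanoyl]-1,3-oxazolidin-2-one | O=C([C@@H](OCc1ccccc1)[C@H](O)c1ccc(OCc2ccccc2)c(OCc2ccccc2)c1)N1C(=O)OC[C@@H]1Cc1ccccc1
F6 | step 5 | (2S,3R)-2-(benzyloxy)-3-[3,4-bis(benzyloxy)phenyl]-3-hydroxy-N-methoxy-N-methylpropanamide | CON(C)C(=O)[C@@H](OCc1ccccc1)[C@H](O)c1ccc(OCc2ccccc2)c(OCc2ccccc2)c1
F7 | step 5 | (2R,3S)-3,7-bis(benzyloxy)-2-[3,4-bis(benzyloxy)phenyl]-5-chloro-2,3-dihydro-4H-chromen-4-one | O=C1[C@@H](OCc2ccccc2)[C@@H](c2ccc(OCc3ccccc3)c(OCc3ccccc3)c2)Oc2cc(OCc3ccccc3)cc(Cl)c12
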